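## Retrosynthetic overview

1. The ring A bromide goes in last: 20 ⇐ vinyl bromide 19 ⇐ ketone 17, with a radical hydrogenation that leaves Br equatorial.
2. Ring A ⇐ enone 14 (two α′-methylations, C=C hydrogenation) ⇐ keto aldehyde 12 by intramolecular aldol condensation.
3. Key C–C bond: 12 ⇐ aldehyde 10 + methyl vinyl ketone 11, an enamine-catalysed asymmetric Michael addition that sets the ring A methine carbon.
4. 10 ⇐ bromoetherification and ozonolysis of (R)-allyl carbinol 7 ⇐ spiro-epoxide 6 ⇐ Sharpless epoxidation of the Birch diene 2 from 4-methylbenzyl alcohol 1.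
5. Ring order: cyclohexene (from the arene) → 7-oxabicyclo[2.2.1]heptane → cyclohexane ring A.

Assumption: the SMILES descriptors are taken at face value, so the target is (1R,2R,4S)-2-bromo-4-[(1S,4S)-4-bromo-3,3-dimethylcyclohexyl]-1-methyl-7-oxabicyclo[2.2.1]heptane (bicyclic Br endo, anti to the oxygen bridge; ring A substituents trans and both equatorial).

## Route

Step 1
Reactants: 1 4-methylbenzyl alcohol
Product: 2 (4-methylcyclohexa-1,4-dien-1-yl)methanol
Conditions: Li (3.5 equiv), NH3(l)/THF, t-BuOH, −78 °C; then NH4Cl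
Reagents that add atoms: none
Why: Birch reduction leaves both donor-substituted carbons sp2 and gives the 1,4-diene, the lithium alkoxide formed in situ disfavouring benzylic C–O cleavage.

Step 2
Reactants: 2 (4-methylcyclohexa-1,4-dien-1-yl)methanol
Product: 3 [(1S,6S)-4-methyl-7-oxabicyclo[4.1.0]hept-3-en-1-yl]methanol
Conditions: Ti(O-i-Pr)4 (10 mol%), L-(+)-diethyl tartrate (12 mol%), t-BuOOH (2 equiv), 4 Å molecular sieves, CH2Cl2, −20 °C
Reagents that add atoms: tert-butyl hydroperoxide, CC(C)(C)OO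
Why: Sharpless asymmetric epoxidation is hydroxyl-directed, so only the allylic double bond reacts, and L-(+)-tartrate gives the (S) configuration at the hydroxymethyl-bearing carbon, the same sense as the (2S)-epoxy alcohols it gives from other primary allylic alcohols.

Step 3
Reactants: 3 [(1S,6S)-4-methyl-7-oxabicyclo[4.1.0]hept-3-en-1-yl]methanol
Product: 4 (1S)-1-(hydroxymethyl)-4-methylcyclohex-3-en-1-ol
Conditions: LiAlH4 (1.2 equiv), THF, 0 °C → rt; aqueous work-up
Reagents that add atoms: none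
Why: Hydride opens the epoxide by SN2 attack at the less substituted ring carbon, so the tertiary C–O bond and its configuration are untouched.

Step 4
Reactants: 4 (1S)-1-(hydroxymethyl)-4-methylcyclohex-3-en-1-ol
Product: 6 (3S)-6-methyl-1-oxaspiro[2.5]oct-5-ene, via primary tosylate 5 (not isolated)
Conditions: TsCl (1.05 equiv), Et3N, DMAP (cat.), CH2Cl2, 0 °C; then K2CO3, MeOH, rt
Reagents that add atoms: p-toluenesulfonyl chloride, Cc1ccc(cc1)S(Cl)(=O)=O (its atoms stay only in 5)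
Why: Selective sulfonylation of the primary alcohol is followed by intramolecular Williamson closure by the tertiary alkoxide, which breaks no bond at the stereocenter.

Step 5
Reactants: 6 (3S)-6-methyl-1-oxaspiro[2.5]oct-5-ene
Product: 7 (1R)-4-methyl-1-(prop-2-en-1-yl)cyclohex-3-en-1-ol
Conditions: CH2=CHMgBr (2 equiv), CuI (10 mol%), THF, −30 → 0 °C; aq NH4Cl
Reagents that add atoms: vinylmagnesium bromide, C=C[Mg]Br
Why: Copper-catalysed Grignard opening of the 2,2-disubstituted epoxide occurs at the CH2 terminus, so the carbinol center is retained.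

Step 6
Reactants: 7 (1R)-4-methyl-1-(prop-2-en-1-yl)cyclohex-3-en-1-ol
Product: 8 (1R,2R,4R)-2-bromo-1-methyl-4-(prop-2-en-1-yl)-7-oxabicyclo[2.2.1]heptane
Conditions: NBS (1.1 equiv), CH2Cl2, 0 °C, dark
Reagents that add atoms: N-bromosuccinimide, O=C1CCC(=O)N1Br
Why: In this bromoetherification the bromonium ion forms on the electron-rich trisubstituted alkene and the tertiary OH attacks the methyl-bearing carbon from the opposite face, so the carbinol center fixes both new centers and Br ends endo, anti to the oxygen bridge.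

Step 7
Reactants: 8 (1R,2R,4R)-2-bromo-1-methyl-4-(prop-2-en-1-yl)-7-oxabicyclo[2.2.1]heptane
Product: 10 2-[(1R,3R,4R)-3-bromo-4-methyl-7-oxabicyclo[2.2.1]heptan-1-yl]acetaldehyde, via ozonide 9 (not isolated)
Conditions: O3, CH2Cl2, −78 °C; then PPh3, −78 °C → rt
Reagents that add atoms: ozone, [O-][O+]=O
Why: Ozonolysis with reductive work-up cleaves the only remaining alkene to the aldehyde, and the ether and the secondary bromide are inert.

Step 8
Reactants: 10 2-[(1R,3R,4R)-3-bromo-4-methyl-7-oxabicyclo[2.2.1]heptan-1-yl]acetaldehyde; 11 methyl vinyl ketone (but-3-en-2-one)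
Product: 12 (2S)-2-[(1S,3R,4R)-3-bromo-4-methyl-7-oxabicyclo[2.2.1]heptan-1-yl]-5-oxohexanal
Conditions: (S)-2-[methoxy(diphenyl)methyl]pyrrolidine (10 mol%), ethyl 3,4-dihydroxybenzoate (20 mol%), 11 (3 equiv), no solvent, 4 °C, 48 h
Reagents that add atoms: none
Why: In this enamine-catalysed asymmetric Michael addition the E-enamine is attacked on the face away from the diarylmethyl group, giving the (S) center under catalyst control, since the adjacent quaternary carbon carries two nearly identical ring arms and exerts no bias.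

Step 9
Reactants: 12 (2S)-2-[(1S,3R,4R)-3-bromo-4-methyl-7-oxabicyclo[2.2.1]heptan-1-yl]-5-oxohexanal
Product: 14 (4R)-4-[(1S,3R,4R)-3-bromo-4-methyl-7-oxabicyclo[2.2.1]heptan-1-yl]cyclohex-2-en-1-one, via aldol 13 (not isolated)
Conditions: LiOH·H2O (1 equiv), i-PrOH, 0 °C → rt
Reagents that add atoms: none
Why: Intramolecular aldol condensation of the methyl ketone enolate onto the aldehyde closes the six-membered ring faster than the α-branched aldehyde enolizes, which should spare both the stereocenter and the β-ether.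

Step 10
Reactants: 14 (4R)-4-[(1S,3R,4R)-3-bromo-4-methyl-7-oxabicyclo[2.2.1]heptan-1-yl]cyclohex-2-en-1-one
Product: 15 (4R)-4-[(1S,3R,4R)-3-bromo-4-methyl-7-oxabicyclo[2.2.1]heptan-1-yl]-6-methylcyclohex-2-en-1-one (both C6 epimers)
Conditions: LiN(i-Pr)2 (1.1 equiv), THF, −78 °C; MeI (1.5 equiv), −78 → −20 °C
Reagents that add atoms: iodomethane, CI
Why: Kinetic α′-deprotonation of the enone gives the cross-conjugated enolate, which is methylated by SN2 without touching the γ-stereocenter.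

Step 11
Reactants: 15 (4R)-4-[(1S,3R,4R)-3-bromo-4-methyl-7-oxabicyclo[2.2.1]heptan-1-yl]-6-methylcyclohex-2-en-1-one
Product: 16 (4R)-4-[(1S,3R,4R)-3-bromo-4-methyl-7-oxabicyclo[2.2.1]heptan-1-yl]-6,6-dimethylcyclohex-2-en-1-one
Conditions: LiN(i-Pr)2 (1.3 equiv), THF, −78 °C; MeI (3 equiv), DMPU, −78 → 0 °C
Reagents that add atoms: iodomethane, CI
Why: A second kinetic α′-enolate alkylation installs the geminal dimethyl group and removes the C6 stereocenter, so both epimers of 15 converge.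

Step 12
Reactants: 16 (4R)-4-[(1S,3R,4R)-3-bromo-4-methyl-7-oxabicyclo[2.2.1]heptan-1-yl]-6,6-dimethylcyclohex-2-en-1-one
Product: 17 (4S)-4-[(1S,3R,4R)-3-bromo-4-methyl-7-oxabicyclo[2.2.1]heptan-1-yl]-2,2-dimethylcyclohexan-1-one
Conditions: H2 (3 atm), RhCl(PPh3)3 (10 mol%), benzene–EtOH, rt
Reagents that add atoms: none
Why: Homogeneous (Wilkinson) hydrogenation saturates the disubstituted enone C=C without hydrogenolysis of the secondary C–Br bond.

Step 13
Reactants: 17 (4S)-4-[(1S,3R,4R)-3-bromo-4-methyl-7-oxabicyclo[2.2.1]heptan-1-yl]-2,2-dimethylcyclohexan-1-one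
Product: 18 [(4S)-4-[(1S,3R,4R)-3-bromo-4-methyl-7-oxabicyclo[2.2.1]heptan-1-yl]-2,2-dimethylcyclohexylidene]hydrazine
Conditions: N2H4·H2O (10 equiv), Et3N, EtOH, 80 °C
Reagents that add atoms: hydrazine, NN
Why: Condensation with excess hydrazine gives the hydrazone even of the α,α-dimethyl ketone, and the hindered bicyclic bromide resists substitution and elimination.

Step 14
Reactants: 18 [(4S)-4-[(1S,3R,4R)-3-bromo-4-methyl-7-oxabicyclo[2.2.1]heptan-1-yl]-2,2-dimethylcyclohexylidene]hydrazine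
Product: 19 (1R,2R,4S)-2-bromo-4-[(1S)-4-bromo-5,5-dimethylcyclohex-3-en-1-yl]-1-methyl-7-oxabicyclo[2.2.1]heptane
Conditions: NBS (2.2 equiv), pyridine, CH2Cl2, −10 °C → rt
Reagents that add atoms: N-bromosuccinimide, O=C1CCC(=O)N1Br
Why: Barton-type halogenation of the hydrazone (oxidation to the diazo compound, bromination, loss of N2, loss of a proton) gives the vinyl bromide, and only one regioisomer is possible because the other α-carbon is quaternary.

Step 15
Reactants: 19 (1R,2R,4S)-2-bromo-4-[(1S)-4-bromo-5,5-dimethylcyclohex-3-en-1-yl]-1-methyl-7-oxabicyclo[2.2.1]heptane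
Product: 20 (1R,2R,4S)-2-bromo-4-[(1S,4S)-4-bromo-3,3-dimethylcyclohexyl]-1-methyl-7-oxabicyclo[2.2.1]heptane
Conditions: Mn(dpm)3 (10 mol%; dpm = 2,2,6,6-tetramethylheptane-3,5-dionate), PhSiH3 (2 equiv), t-BuOOH (2 equiv), i-PrOH, rt
Reagents that add atoms: none
Why: Hydrogen-atom-transfer hydrogenation tolerates C–Br bonds, and the α-bromo radical takes its second hydrogen axially, on the face away from the axial methyl, so Br ends equatorial and trans to the equatorial ring A substituent, giving the (S) center.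

## Compound list

1 | 4-methylbenzyl alcohol | Cc1ccc(CO)cc1 | starting material
2 | (4-methylcyclohexa-1,4-dien-1-yl)methanol | CC1=CCC(CO)=CC1 | intermediate
3 | [(1S,6S)-4-methyl-7-oxabicyclo[4.1.0]hept-3-en-1-yl]methanol | OC[C@@]12CC=C(C)C[C@@H]1O2 | intermediate
4 | (1S)-1-(hydroxymethyl)-4-methylcyclohex-3-en-1-ol | OC[C@@]1(O)CC=C(C)CC1 | intermediate
5 | [(1S)-1-hydroxy-4-methylcyclohex-3-en-1-yl]methyl 4-methylbenzenesulfonate | Cc1ccc(cc1)S(=O)(=O)OC[C@@]1(O)CC=C(C)CC1 | intermediate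
6 | (3S)-6-methyl-1-oxaspiro[2.5]oct-5-ene | CC1=CC[C@@]2(CC1)CO2 | intermediate
7 | (1R)-4-methyl-1-(prop-2-en-1-yl)cyclohex-3-en-1-ol | C=CC[C@@]1(O)CC=C(C)CC1 | intermediate
8 | (1R,2R,4R)-2-bromo-1-methyl-4-(prop-2-en-1-yl)-7-oxabicyclo[2.2.1]heptane | C=CC[C@@]12CC[C@@](C)(O1)[C@H](Br)C2 | intermediate
9 | 3-{[(1R,3R,4R)-3-bromo-4-methyl-7-oxabicyclo[2.2.1]heptan-1-yl]methyl}-1,2,4-trioxolane (ozonide, both epimers) | C1OC(C[C@@]23CC[C@@](C)(O2)[C@H](Br)C3)OO1 | intermediate
10 | 2-[(1R,3R,4R)-3-bromo-4-methyl-7-oxabicyclo[2.2.1]heptan-1-yl]acetaldehyde | O=CC[C@@]12CC[C@@](C)(O1)[C@H](Br)C2 | intermediate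
11 | methyl vinyl ketone (but-3-en-2-one) | CC(=O)C=C | starting material
12 | (2S)-2-[(1S,3R,4R)-3-bromo-4-methyl-7-oxabicyclo[2.2.1]heptan-1-yl]-5-oxohexanal | CC(=O)CC[C@H](C=O)[C@@]12CC[C@@](C)(O1)[C@H](Br)C2 | intermediate
13 | (4R)-4-[(1S,3R,4R)-3-bromo-4-methyl-7-oxabicyclo[2.2.1]heptan-1-yl]-3-hydroxycyclohexan-1-one (both carbinol epimers) | O=C1CC(O)[C@@H](CC1)[C@@]23CC[C@@](C)(O2)[C@H](Br)C3 | intermediate
14 | (4R)-4-[(1S,3R,4R)-3-bromo-4-methyl-7-oxabicyclo[2.2.1]heptan-1-yl]cyclohex-2-en-1-one | O=C1C=C[C@@H](CC1)[C@@]23CC[C@@](C)(O2)[C@H](Br)C3 | intermediate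
15 | (4R)-4-[(1S,3R,4R)-3-bromo-4-methyl-7-oxabicyclo[2.2.1]heptan-1-yl]-6-methylcyclohex-2-en-1-one (both C6 epimers) | O=C1C=C[C@@H](CC1C)[C@@]23CC[C@@](C)(O2)[C@H](Br)C3 | intermediate
16 | (4R)-4-[(1S,3R,4R)-3-bromo-4-methyl-7-oxabicyclo[2.2.1]heptan-1-yl]-6,6-dimethylcyclohex-2-en-1-one | O=C1C=C[C@@H](CC1(C)C)[C@@]23CC[C@@](C)(O2)[C@H](Br)C3 | intermediate
17 | (4S)-4-[(1S,3R,4R)-3-bromo-4-methyl-7-oxabicyclo[2.2.1]heptan-1-yl]-2,2-dimethylcyclohexan-1-one | O=C1CC[C@@H](CC1(C)C)[C@@]23CC[C@@](C)(O2)[C@H](Br)C3 | intermediate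
18 | [(4S)-4-[(1S,3R,4R)-3-bromo-4-methyl-7-oxabicyclo[2.2.1]heptan-1-yl]-2,2-dimethylcyclohexylidene]hydrazine | NN=C1CC[C@@H](CC1(C)C)[C@@]23CC[C@@](C)(O2)[C@H](Br)C3 | intermediate
19 | (1R,2R,4S)-2-bromo-4-[(1S)-4-bromo-5,5-dimethylcyclohex-3-en-1-yl]-1-methyl-7-oxabicyclo[2.2.1]heptane | BrC1=CC[C@@H](CC1(C)C)[C@@]23CC[C@@](C)(O2)[C@H](Br)C3 | intermediate
20 | (1R,2R,4S)-2-bromo-4-[(1S,4S)-4-bromo-3,3-dimethylcyclohexyl]-1-methyl-7-oxabicyclo[2.2.1]heptane | CC1(C)C[C@@H]([C@@]23CC[C@@](C)(O2)[C@H](Br)C3)CC[C@@H]1Br | target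

## Step count and risks

Total steps: 15. Longest linear sequence: 15 steps (1 → 20); methyl vinyl ketone 11 enters at step 8.

Three steps most likely to fail:

Step 8 (Michael addition). The aldehyde is neopentyl-like and β-alkoxy, so the enamine may form slowly or expel the bridging ether oxygen. The fallback sets out from 10 and comes back at 12. Aldehyde 10 is condensed with (R)-1-amino-2-(methoxymethyl)pyrrolidine to give the hydrazone F1. F1 is deprotonated with LiN(i-Pr)2 at −78 °C and alkylated at −100 °C with 2-(2-iodoethyl)-2-methyl-1,3-dioxolane to give the alkylated hydrazone F2, the auxiliary now setting the same (S) aldehyde center at a temperature where β-elimination is slow. Ozonolysis at −78 °C frees the ketal aldehyde F3, and pyridinium p-toluenesulfonate in wet acetone removes the ketal to give 12.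

Step 9 (aldol condensation). Hydroxide can epimerize the α-branched aldehyde or open the oxabicycle by β-elimination before ring closure. The fallback sets out from 12 and comes back at 14, closing the ring by metathesis instead. Aldehyde-selective methylenation of 12 with Zn, CH2I2 and Ti(O-i-Pr)4 gives the alkenyl ketone F4, which no longer has an acidic hydrogen next to the ether. Kinetic deprotonation on the methyl side with LiN(i-Pr)2 and a Mannich reaction with CH2=NMe2+ I− give the Mannich base F5. N-methylation with MeI and elimination with NaHCO3 give the dienone F6, and ring-closing metathesis with the second-generation Grubbs catalyst in CH2Cl2 at 40 °C gives 14.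

Step 15 (radical hydrogenation of the vinyl bromide). Loss of bromine, or hydrogen delivery from the wrong face, would give the debrominated product or the axial bromide. The fallback sets out from 17 and comes back at 20. Reduction of 17 with LiBH(s-Bu)3 at −78 °C attacks equatorially and gives the axial alcohol F7. Tf2O and pyridine at −20 °C give the triflate F8, and Bu4NBr in toluene displaces it by SN2 with inversion to the equatorial bromide 20; elimination is the expected competitor at this neopentyl center.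

## Further compounds

F1 | step 8 | (E)-2-[(1R,3R,4R)-3-bromo-4-methyl-7-oxabicyclo[2.2.1]heptan-1-yl]-N-[(2R)-2-(methoxymethyl)pyrrolidin-1-yl]ethan-1-imine | COC[C@H]1CCCN1/N=C/C[C@@]23CC[C@@](C)(O2)[C@H](Br)C3
F2 | step 8 | (1E,2R)-2-[(1S,3R,4R)-3-bromo-4-methyl-7-oxabicyclo[2.2.1]heptan-1-yl]-N-[(2R)-2-(methoxymethyl)pyrrolidin-1-yl]-4-(2-methyl-1,3-dioxolan-2-yl)butan-1-imine | COC[C@H]1CCCN1/N=C/[C@@H](CCC2(C)OCCO2)[C@@]34CC[C@@](C)(O3)[C@H](Br)C4
F3 | step 8 | (2S)-2-[(1S,3R,4R)-3-bromo-4-methyl-7-oxabicyclo[2.2.1]heptan-1-yl]-4-(2-methyl-1,3-dioxolan-2-yl)butanal | O=C[C@@H](CCC1(C)OCCO1)[C@@]23CC[C@@](C)(O2)[C@H](Br)C3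
F4 | step 9 | (5R)-5-[(1S,3R,4R)-3-bromo-4-methyl-7-oxabicyclo[2.2.1]heptan-1-yl]hept-6-en-2-one | CC(=O)CC[C@H](C=C)[C@@]12CC[C@@](C)(O1)[C@H](Br)C2
F5 | step 9 | (6R)-6-[(1S,3R,4R)-3-bromo-4-methyl-7-oxabicyclo[2.2.1]heptan-1-yl]-1-(dimethylamino)oct-7-en-3-one | CN(C)CCC(=O)CC[C@H](C=C)[C@@]12CC[C@@](C)(O1)[C@H](Br)C2
F6 | step 9 | (6R)-6-[(1S,3R,4R)-3-bromo-4-methyl-7-oxabicyclo[2.2.1]heptan-1-yl]octa-1,7-dien-3-one | C=CC(=O)CC[C@H](C=C)[C@@]12CC[C@@](C)(O1)[C@H](Br)C2
F7 | step 15 | (1R,4S)-4-[(1S,3R,4R)-3-bromo-4-methyl-7-oxabicyclo[2.2.1]heptan-1-yl]-2,2-dimethylcyclohexan-1-ol | CC1(C)C[C@@H]([C@@]23CC[C@@](C)(O2)[C@H](Br)C3)CC[C@H]1O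
F8 | step 15 | (1R,4S)-4-[(1S,3R,4R)-3-bromo-4-methyl-7-oxabicyclo[2.2.1]heptan-1-yl]-2,2-dimethylcyclohexyl trifluoromethanesulfonate | CC1(C)C[C@@H]([C@@]23CC[C@@](C)(O2)[C@H](Br)C3)CC[C@H]1OS(=O)(=O)C(F)(F)F
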